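## Structural features

The target is a constitutionally unsymmetrical dimer of two oxolane lignan units of the olivil type. Each unit is an oxolane (O1, C2 aryl, C3 bearing C9H2OH, C4 a tertiary carbinol bearing the benzylic carbon C7', C5H2) with the 2S,3R,4S configuration. The units are joined by one biaryl bond between C5 of ring A, the C2 aryl group of oxolane 1, and C5' of ring B, the C7' benzyl ring of oxolane 2; both biaryl carbons are ortho to a phenolic oxygen. In each oxolane three stereocentres are contiguous: the C2 aryl group is trans to the C3 hydroxymethyl group, and that group is cis to the C4 benzyl group, so the C4 hydroxyl lies on the face of the C2 aryl group. Fragile elements are the four free phenols, the two benzylic ether bonds C2–O1 para to a phenolic oxygen (ionised by acid, open to hydrogenolysis), and the readiness of the derived cations to be attacked by the C7' ring with closure of an aryltetralin. The real difficulty is twofold: the C3/C4 pair with a fully substituted carbinol carbon must be set twice, and the halves are not equivalent, because the biaryl gives ring A to one oxolane as its C2 aryl group and ring B to the other as its C7' group. The key step uses the fact that C2 of each oxolane is a benzylic carbon para to O-4 of its aryl ring (ring A in oxolane 1, the outer guaiacyl ring in oxolane 2) and sits next to C3. Both O1–C2 bonds can therefore be closed last by capture of benzylic cations by the C5 hydroxyls, with C3 dictating the configuration at C2.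

## Logic of the disconnections

**31 back to 30.** The four aryl O–CH2Ph bonds are cut. Phenols cannot pass through organolithium, enolate and hydride chemistry, and a para ether oxygen is wanted as a donor in the ring closure; benzyl serves both purposes and leaves without acid or base. The skeleton is not simplified, but all earlier steps become feasible. The forward step must stop at the aryl ethers and spare the two benzylic C2–O1 bonds.

**30 back to 29.** Both O1–C2 bonds are cut. These are the only ring bonds that can form reversibly, through cations stabilised by the para oxygen. Two rings and two stereocentres disappear, and the carbinol carbons of 29 may be epimer mixtures. The forward step must give oxygen capture by the C5 hydroxyl only, five-membered rings only, and the 2,3-trans isomer.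

**29 back to 28 and 27.** The two O–Si bonds are restored, then the carbinol C–H bonds and the C–H bonds of the C5 and C9 hydroxymethyl groups are removed, which turns each half into an aryl keto lactone carrying a menthyl acetal. The C3/C4 pair is far easier to control in a five-membered lactone than in a chain. One hydride reagent must reduce ketone, lactone and acetal carbon in a single operation without touching C3, and the tertiary oxygen must stay silylated until the oxidant and the hydride have been used.

**27 back to 26.** The two ketone oxygens are exchanged for dithiane sulfur, because the future C2 carbons must have acted as nucleophiles. The unmasking has to tolerate four electron-rich arenes and must not enolise the adjacent C3.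

**26 back to 24 and 18.** The C4–C7' bond of oxolane 2 is cut between the lactone α-carbon and the ring B methylene. This is the fragment union: ring B is the benzylic electrophile of one half while ring A was the acyl-anion carrier of the other. The molecule falls into a small lactone and a lactone that carries the biaryl. The alkylation must occur anti to the dithianyl group, and 18 must have no acidic hydrogen.

**18 back to 17, and 17 back to 13 and 15 (15 from 14).** The C–Br bond is traced to a silyl ether that survived the anion chemistry, and the C4–C7' bond of oxolane 1 is cut in the same way as above. The silyl ether must be exchanged for bromide without loss of the tertiary silyl ether.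

**13 back to 12, and 12 back to 8 and 9.** The O–Si bond is removed; then the bond between the dithiane carbon (future C2) and the lactone β-carbon (future C3) and the α C–O bond are cut. One tandem operation adds the aryl dithiane anion anti to the menthyloxy group of 9 and oxygenates the enolate. Oxygen has to be introduced before the benzyl group, because the last electrophile enters anti to the dithianyl group and the benzyl group must end up there.

**8 back to 6 and 4 (through 7); 6 from 5; 5 and 4 from 2; 2 from 1, with 3 for the dithiane.** The biaryl bond is cut so that the two rings are differentiated from the start (dithiane on ring A, silyloxymethyl on ring B). No dialdehyde has to be desymmetrised. The coupling must tolerate sulfur and one ortho substituent on each partner.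

**24 back to 23, 23 back to 20 and 9, 20 back to 19 and 3.** The same three operations as for the other half, on the simple guaiacyl dithiane.

## Other disconnections considered

**Alternative 1:** The cut runs through C2–C3 and O1–C5 of oxolane 1, with a dimethylphenylsilyl group at C4 standing in for the hydroxyl. In the forward sense a chiral Sc(OTf)3–pybox Lewis acid would activate the ring A aldehyde A3, which already carries a protected oxolane 2. The (E)-allylsilane A2 would attack through C3 anti to silicon, silicon would shift from C5 to C4, and the alkoxide would close on C5 to give A1. Stereoretentive Tamao–Fleming oxidation, desilylation and hydrogenolysis would follow.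
- In its favour: the step is convergent and would create two ring bonds and all three stereocentres of oxolane 1 at once, with the C3/C4 relation fixed by the alkene geometry of A2. On bonds and stereocentres made per step it is better than the chosen plan, whose key step makes one bond and one stereocentre per ring.
- Against it here: A3 is an electron-rich aldehyde with a single binding point, a poor partner for a chiral Lewis acid. The disubstituted alkene carbon of A2 leads to a tertiary β-silyl cation in which loss of silicon (plain allylation) competes with the 1,2-shift. The C2–O1 bond of A1 is para-alkoxybenzylic and could ionise under the Lewis acid. Oxidation of a hindered tertiary C–SiMe2Ph bond needs electrophilic activation of the phenyl group, which four electron-rich arenes are unlikely to tolerate. Only oxolane 1 is formed, so oxolane 2 needs its own pass.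
- Comparison: on structure the two plans are equal in that both need the unsymmetrical biaryl beforehand. On mechanism the alternative rests on kinetic catalyst control at C2, whereas the chosen plan lets C3 set C2 under reversible conditions. On step economy the alternative needs three operations after its key step against one, and two separate ring-forming passes against one two-fold closure.

**Alternative 2:** The cut runs through C2–C3 and C4–C5 of both oxolanes, with an acetyl group at C4 as the precursor of the hydroxyl. In the forward sense SnCl4 would open both acetal rings of the bis-dioxolane A5 (acetal carbons as epimer mixtures; carbinol carbons drawn for the chair that places the tin-bound oxygen equatorial). Each trisubstituted alkene would attack its oxocarbenium carbon, and C5 would then shift to the cationic C4, giving A4. Baeyer–Villiger oxidation, ester cleavage and hydrogenolysis would follow.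
- In its favour: the step is two-fold, as in the chosen plan (equal). It would form the quaternary C4 together with both ring C–C bonds and relay three stereocentres per ring from the alkene geometry through a chair arrangement with the aryl group equatorial. Setting the C3/C4 relation in the ring-forming event itself is better than the chosen plan, which needs separate addition and alkylation steps for it.
- Against it here: the only resident stereocentre that can choose between the two enantiomeric chairs is the tertiary carbinol carbon of A5, whose methyl group and metal-bound oxygen are of similar size, and C5 is unsubstituted, so absolute control is doubtful. SnCl4 is a stronger acid than the chosen catalyst and would meet four benzyl ethers and para-alkoxybenzylic ether products, with the same aryltetralin hazard. The acetyl-to-hydroxyl exchange needs a peracid in the presence of electron-rich arenes. A5 itself needs two stereodefined trisubstituted alkenes and two enantioenriched tertiary allylic diols.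
- Comparison: on structure it builds more per step. On mechanism it has a kinetic cation cascade against a reversible capture. On step economy it needs three operations after the key step against one, and a precursor no shorter than 29.

**Alternative 3:** The cut is made at the C4–C7' bonds of both halves, with C7' held beforehand as an arylmethyl ether on the C9 oxygen. In the forward sense irradiation above 300 nm of the bis(oxolan-4-one) A7 would let each ketone abstract a benzylic hydrogen from C7'. The 1,5-biradicals would close the C4–C7' bonds and give the bis(bridgehead-hydroxy furofuran) A6. Reductive opening of the C7'–O bonds, pivalate removal and debenzylation would follow.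
- In its favour: no reagent is needed and no strong base is used. The cis ring fusion of the bicycle forces the C4 hydroxyl onto the face of the C3 hydrogen, exactly the C3/C4 relation of the target. On this point it is the equal of, or better than, the chosen plan, which relies on steric approach control of an enolate. C3 of A7 is α to the ketone and should settle 2,3-trans on its own.
- Against it here: the carbonyl is flanked by the ring oxygen at C5, so α-cleavage (Norrish type 1) and hydrogen back-transfer compete with closure. Four electron-rich arenes can quench the excited ketone. The later reductive opening must distinguish two benzylic C–O bonds in each bicycle (C7'–O against C2–O1) only by the electronic difference between benzyloxy- and pivaloyloxy-substituted rings. Two kinds of phenol protection are needed.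
- Comparison: on structure it closes two extra rings that must be opened again. On mechanism it has a photochemical biradical step with several exits against an acid-catalysed equilibrium with one main side path. On step economy it needs two to three operations after the key step against one, while its two-fold character equals that of the chosen plan.

Key step: step 18

**Remarks on the chemistry (assumptions)**
- The carbon hydroxylated in steps 6 and 12 and the carbinol carbons formed in step 16 are carried as epimer mixtures, because each becomes planar again later (enolate in steps 9 and 14, cation in step 18).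
- Compounds 1, 3, 9, 14 and 19 are taken as purchasable; partly converted species of the two-fold steps 15 to 19 are not numbered separately.
- Check of configuration: with the menthyloxy group of 9 on C5 (R), anti addition and anti benzylation lead to C3 R and C4 S (oxolane numbering) in both halves, which are the descriptors of 29, 30 and 31. No structure needed correction.
- The design was tightened at four points:
  - the two biaryl rings are differentiated from the outset (8);
  - the thioacetals are unmasked at the lactone stage, so one LiAlH4 step replaces two hydride steps;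
  - the tertiary oxygens stay silylated through oxidant and hydride;
  - mercury, molybdenum peroxide and hexamethylphosphoramide are avoided.

## Route

Step 1
Reactants: 1 5-bromovanillin (3-bromo-4-hydroxy-5-methoxybenzaldehyde)
Product: 2 4-(benzyloxy)-3-bromo-5-methoxybenzaldehyde
Conditions: BnBr, K2CO3, DMF, 60 °C
Reagents that add atoms: benzyl bromide BrCc1ccccc1
Why: Williamson O-alkylation of the acidic, doubly ortho-substituted phenol; aldehyde and aryl bromide are inert to K2CO3.

Step 2
Reactants: 2 4-(benzyloxy)-3-bromo-5-methoxybenzaldehyde; 3 propane-1,3-dithiol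
Product: 4 2-[4-(benzyloxy)-3-bromo-5-methoxyphenyl]-1,3-dithiane
Conditions: I2 (10 mol %), CH2Cl2, rt
Reagents that add atoms: none
Why: Iodine-catalysed thioacetalisation of an aryl aldehyde, mild enough to leave the aryl benzyl ether alone; the dithiane makes the aldehyde carbon (future C2 of oxolane 1) an acyl-anion equivalent.

Step 3
Reactants: 2 4-(benzyloxy)-3-bromo-5-methoxybenzaldehyde
Product: 5 [4-(benzyloxy)-3-bromo-5-methoxyphenyl]methanol
Conditions: NaBH4, MeOH–THF, 0 °C
Reagents that add atoms: none
Why: Borohydride reduction of the aldehyde; aryl bromide and benzyl ether are untouched.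

Step 4
Reactants: 5 [4-(benzyloxy)-3-bromo-5-methoxyphenyl]methanol
Product: 6 {[4-(benzyloxy)-3-bromo-5-methoxyphenyl]methoxy}(tert-butyl)dimethylsilane
Conditions: tBuMe2SiCl, imidazole, DMF, rt
Reagents that add atoms: tert-butyldimethylsilyl chloride CC(C)(C)[Si](C)(C)Cl
Why: Standard silylation of a primary alcohol; the silyl ether carries the future benzylic electrophile of ring B through the organolithium steps.

Step 5
Reactants: 6 {[4-(benzyloxy)-3-bromo-5-methoxyphenyl]methoxy}(tert-butyl)dimethylsilane; 4 2-[4-(benzyloxy)-3-bromo-5-methoxyphenyl]-1,3-dithiane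
Product: 8 2-{2,2'-bis(benzyloxy)-5'-[(tert-butyldimethylsilyloxy)methyl]-3,3'-dimethoxybiphenyl-5-yl}-1,3-dithiane (ring A carries the dithiane and ring B the silyloxymethyl group), via arylboronic pinacol ester 7 (not isolated)
Conditions: B2pin2, KOAc, Pd(dppf)Cl2 (3 mol %), 1,4-dioxane, 90 °C; then 4, K3PO4 (aq), 90 °C
Reagents that add atoms: bis(pinacolato)diboron CC1(C)OB(OC1(C)C)B1OC(C)(C)C(C)(C)O1 (its boron group is carried by 7 only)
Why: Miyaura borylation of the sulfur-free bromide, then Suzuki–Miyaura coupling in the same flask; zerovalent palladium inserts into C–Br bonds that each have only one ortho substituent, and joining two differently functionalised rings avoids any desymmetrisation.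

Step 6
Reactants: 8 biaryl dithiane (as named in step 5); 9 (5R)-5-[(1R,2S,5R)-menthyloxy]furan-2(5H)-one
Product: 12 (4R,5R)-3-hydroxy-5-[(1R,2S,5R)-menthyloxy]-4-[2-(biaryl)-1,3-dithian-2-yl]oxolan-2-one (biaryl as in 8, bonded through C5 of ring A; C3 as epimer mixture), via 2-lithio-1,3-dithiane 10 (not isolated), via lithium lactone enolate 11 (not isolated)
Conditions: n-BuLi, THF, −78 → −20 °C; 9, −78 °C; then 2-(phenylsulfonyl)-3-phenyloxaziridine, −78 °C; NH4Cl (aq)
Reagents that add atoms: 2-(phenylsulfonyl)-3-phenyloxaziridine O=S(=O)(N1OC1c1ccccc1)c1ccccc1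
Why: Tandem conjugate addition–enolate oxygenation: the soft aryl dithiane anion adds 1,4 to the butenolide anti to the menthyloxy group, which sets the future C3 of oxolane 1, and the enolate takes oxygen from the N-sulfonyloxaziridine; the configuration of the hydroxylated carbon is irrelevant.

Step 7
Reactants: 12 hydroxy lactone (as named in step 6)
Product: 13 3-O-triethylsilyl ether of 12
Conditions: Et3SiOTf, 2,6-lutidine, CH2Cl2, −78 → 0 °C
Reagents that add atoms: triethylsilyl triflate CC[Si](CC)(CC)OS(=O)(=O)C(F)(F)F
Why: Silylation of a secondary α-hydroxy lactone with a silyl triflate and a hindered base; the silyl ether blocks oxygen during enolate alkylation and later shields the tertiary carbinol.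

Step 8
Reactants: 14 [4-(benzyloxy)-3-methoxyphenyl]methanol
Product: 15 1-(benzyloxy)-4-(bromomethyl)-2-methoxybenzene
Conditions: PBr3, Et2O, 0 °C
Reagents that add atoms: phosphorus tribromide BrP(Br)Br
Why: Bromination of a benzylic alcohol through its phosphite ester; the bromide is used fresh.

Step 9
Reactants: 13 silyloxy lactone (as named in step 7); 15 1-(benzyloxy)-4-(bromomethyl)-2-methoxybenzene
Product: 17 (3S,4R,5R)-3-[4-(benzyloxy)-3-methoxybenzyl]-5-[(1R,2S,5R)-menthyloxy]-3-(triethylsilyloxy)-4-[2-(biaryl)-1,3-dithian-2-yl]oxolan-2-one (biaryl as in 8), via lithium silyloxy enolate 16 (not isolated)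
Conditions: LiN(iPr)2, THF, −78 °C; then 15, DMPU, −78 → −40 °C
Reagents that add atoms: none
Why: Enolate alkylation: the base removes the only acidic hydrogen, and the planar α-silyloxy enolate is benzylated on the face opposite the bulky aryl dithianyl group on the neighbouring carbon (the menthyloxy group is one carbon further away), which creates the fully substituted future C4 of oxolane 1 with the benzyl group cis to the future C9 carbon.

Step 10
Reactants: 17 benzylated lactone (as named in step 9)
Product: 18 benzylic bromide: 17 with CH2Br in place of the silyloxymethyl group on ring B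
Conditions: Ph3PBr2, CH2Cl2, 0 °C → rt
Reagents that add atoms: dibromotriphenylphosphorane BrP(Br)(c1ccccc1)(c1ccccc1)c1ccccc1
Why: Direct conversion of a primary silyl ether to the bromide (oxygen attacks phosphorus, bromide removes silicon, bromide then displaces the oxyphosphonium group); the tertiary triethylsilyl ether is too hindered to react, and phosphorus-bound bromine should not attack thioacetal sulfur.

Step 11
Reactants: 19 4-(benzyloxy)-3-methoxybenzaldehyde; 3 propane-1,3-dithiol
Product: 20 2-[4-(benzyloxy)-3-methoxyphenyl]-1,3-dithiane
Conditions: I2 (10 mol %), CH2Cl2, rt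
Reagents that add atoms: none
Why: Thioacetalisation as in step 2; this carbon becomes C2 of oxolane 2.

Step 12
Reactants: 20 2-[4-(benzyloxy)-3-methoxyphenyl]-1,3-dithiane; 9 (5R)-5-[(1R,2S,5R)-menthyloxy]furan-2(5H)-one
Product: 23 (4R,5R)-4-{2-[4-(benzyloxy)-3-methoxyphenyl]-1,3-dithian-2-yl}-3-hydroxy-5-[(1R,2S,5R)-menthyloxy]oxolan-2-one (C3 as epimer mixture), via 2-lithio-1,3-dithiane 21 (not isolated), via lithium lactone enolate 22 (not isolated)
Conditions: n-BuLi, THF, −78 → −20 °C; 9, −78 °C; then 2-(phenylsulfonyl)-3-phenyloxaziridine, −78 °C; NH4Cl (aq)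
Reagents that add atoms: 2-(phenylsulfonyl)-3-phenyloxaziridine O=S(=O)(N1OC1c1ccccc1)c1ccccc1
Why: Same tandem conjugate addition–enolate oxygenation as step 6 on the simpler dithiane; addition anti to the menthyloxy group sets the future C3 of oxolane 2.

Step 13
Reactants: 23 hydroxy lactone (as named in step 12)
Product: 24 3-O-triethylsilyl ether of 23
Conditions: Et3SiOTf, 2,6-lutidine, CH2Cl2, −78 → 0 °C
Reagents that add atoms: triethylsilyl triflate CC[Si](CC)(CC)OS(=O)(=O)C(F)(F)F
Why: Silylation as in step 7.

Step 14
Reactants: 24 silyloxy lactone (as named in step 13); 18 benzylic bromide (as named in step 10)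
Product: 26 bis-lactone: 24 alkylated at C3 (S configuration, new bond trans to the dithianyl group) by the ring B methylene of 18, via lithium silyloxy enolate 25 (not isolated)
Conditions: LiN(iPr)2, THF, −78 °C; then 18, DMPU, −78 → −40 °C
Reagents that add atoms: none
Why: Fragment union by enolate alkylation; 18 has no acidic hydrogen (quaternary lactone carbon, fully substituted dithiane), and attack anti to the dithianyl group sets the future C4 of oxolane 2 as in step 9.

Step 15
Reactants: 26 bis-lactone (as named in step 14)
Product: 27 bis(keto lactone): both 1,3-dithiane-2,2-diyl groups of 26 replaced by C=O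
Conditions: PhI(O2CCF3)2, NaHCO3, MeCN–H2O (9:1), 0 °C
Reagents that add atoms: water O
Why: Oxidative dethioacetalisation: the trivalent iodine reagent activates sulfur and the aryl-stabilised thionium ions are hydrolysed. No free hydroxyl or 1,2-diol is present at this stage, and the aroyl group at lactone C4 is already trans to both neighbours, so enolisation should not change C3 of either future oxolane.

Step 16
Reactants: 27 bis(keto lactone) (as named in step 15)
Product: 28 bis(triethylsilyl ether) of bis-tetraol 29 at the two tertiary oxygens (C3 R and C4 S in oxolane numbering in both halves; benzylic carbinols as epimer mixtures)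
Conditions: LiAlH4, THF, −20 °C → rt; aq KNaC4H4O6
Reagents that add atoms: none
Why: Hydride reduction of each aryl ketone to the carbinol (either epimer serves) and of each lactone through ring opening; the acetal carbon is released as an aldehyde with loss of menthoxide and reduced to the C9 hydroxymethyl group, while silyl and benzyl ethers survive.

Step 17
Reactants: 28 bis(triethylsilyl ether) (as named in step 16)
Product: 29 bis-tetraol: two 1-aryl-3-benzyl-2-(hydroxymethyl)butane-1,3,4-triol units on the biaryl (C3 R and C4 S in oxolane numbering in both halves; benzylic carbinols as epimer mixtures; four phenols as benzyl ethers)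
Conditions: Bu4NF, THF, 0 °C → rt
Reagents that add atoms: none
Why: Fluoride cleavage of the tertiary silyl ethers under basic, non-ionising conditions, so the acid-sensitive benzylic carbinols are not touched.

Step 18
Reactants: 29 bis-tetraol (as named in step 17)
Product: 30 tetra-O-benzyl ether of 31 (2S,3R,4S in both oxolanes)
Conditions: (±)-camphor-10-sulfonic acid (20 mol %), CH2Cl2–THF (9:1), 0.01 M, 0 °C → rt; Et3N
Reagents that add atoms: none
Why: Protonation of each benzylic hydroxyl and loss of water gives a benzylic cation delocalised into its para-benzyloxy ring; the C5 hydroxyl adds to it and returns the proton, so the acid is catalytic. The closest known reaction type is the acid-mediated SN1 cycloetherification of benzylic-hydroxy lignan 1,4-diols to 2-aryl oxolanes. Each ring closes in the 5-exo-trig mode, the C5 oxygen attacking the trigonal cationic C2. The two new stereocentres are the two C2 atoms, and each is controlled by its neighbour C3: the aryl group avoids the C3 hydroxymethyl group in the envelope-like transition state and in the product, and either carbinol epimer gives the same planar cation, so all four epimers of 29 should converge on the 2,3-trans isomer, with any cis ether able to re-ionise and equilibrate. Ring size is secured by the substrate, since the C9 and C4 hydroxyls could only close oxetanes. The selectivity to be watched is oxygen against carbon capture, because the C7' ring could attack the cation and close an aryltetralin irreversibly; fast 5-exo oxygen capture, a weak sulfonic acid in catalytic amount, low temperature, high dilution and prompt quenching with base are expected to keep the reaction on the oxygen pathway. The two closures are independent, as the two cationic centres lie on different rings of the biaryl.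

Step 19
Reactants: 30 tetra-O-benzyl ether (as named in step 18)
Product: 31 target, the bis-oxolane tetraphenol (2S,3R,4S in both oxolanes)
Conditions: H2 (1 atm), Pd/C (10 wt %), EtOAc–EtOH (1:1), rt, stopped at full conversion
Reagents that add atoms: none
Why: Hydrogenolysis of four aryl benzyl ethers; aryl O–CH2Ph bonds should cleave much faster in neutral solvent than the benzylic C2–O1 ring bonds, and no stereocentre is involved.

## Compound list

1 | 5-bromovanillin | COc1cc(C=O)cc(Br)c1O | starting material
2 | 4-(benzyloxy)-3-bromo-5-methoxybenzaldehyde | COc1cc(C=O)cc(Br)c1OCc1ccccc1 | intermediate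
3 | propane-1,3-dithiol | SCCCS | starting material
4 | 2-[4-(benzyloxy)-3-bromo-5-methoxyphenyl]-1,3-dithiane | COc1cc(cc(Br)c1OCc1ccccc1)C1SCCCS1 | intermediate
5 | [4-(benzyloxy)-3-bromo-5-methoxyphenyl]methanol | COc1cc(CO)cc(Br)c1OCc1ccccc1 | intermediate
6 | {[4-(benzyloxy)-3-bromo-5-methoxyphenyl]methoxy}(tert-butyl)dimethylsilane | COc1cc(CO[Si](C)(C)C(C)(C)C)cc(Br)c1OCc1ccccc1 | intermediate
7 | pinacol boronate from 6 (boron in place of bromine) | COc1cc(CO[Si](C)(C)C(C)(C)C)cc(B2OC(C)(C)C(C)(C)O2)c1OCc1ccccc1 | intermediate (not isolated)
8 | biaryl dithiane (ring A: dithiane; ring B: silyloxymethyl) | COc1cc(cc(c1OCc1ccccc1)-c1cc(CO[Si](C)(C)C(C)(C)C)cc(OC)c1OCc1ccccc1)C1SCCCS1 | intermediate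
9 | (5R)-5-[(1R,2S,5R)-menthyloxy]furan-2(5H)-one | C[C@@H]1CC[C@H]([C@@H](C1)O[C@@H]2OC(=O)C=C2)C(C)C | starting material
10 | 2-lithio derivative of 8 | [Li]C1(SCCCS1)c1cc(OC)c(OCc2ccccc2)c(c1)-c1cc(CO[Si](C)(C)C(C)(C)C)cc(OC)c1OCc1ccccc1 | intermediate (not isolated)
11 | lithium enolate of the 1,4-adduct of 10 and 9 (dithianyl trans to menthyloxy) | [Li]OC1=C[C@@H](C2(SCCCS2)c2cc(OC)c(OCc3ccccc3)c(c2)-c2cc(CO[Si](C)(C)C(C)(C)C)cc(OC)c2OCc2ccccc2)[C@H](O[C@@H]2C[C@H](C)CC[C@H]2C(C)C)O1 | intermediate (not isolated)
12 | (4R,5R)-3-hydroxy lactone of the biaryl half, C3 epimers | O=C1O[C@@H](O[C@@H]2C[C@H](C)CC[C@H]2C(C)C)[C@H](C2(SCCCS2)c2cc(OC)c(OCc3ccccc3)c(c2)-c2cc(CO[Si](C)(C)C(C)(C)C)cc(OC)c2OCc2ccccc2)C1O | intermediate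
13 | 3-O-triethylsilyl ether of 12 | O=C1O[C@@H](O[C@@H]2C[C@H](C)CC[C@H]2C(C)C)[C@H](C2(SCCCS2)c2cc(OC)c(OCc3ccccc3)c(c2)-c2cc(CO[Si](C)(C)C(C)(C)C)cc(OC)c2OCc2ccccc2)C1O[Si](CC)(CC)CC | intermediate
14 | [4-(benzyloxy)-3-methoxyphenyl]methanol | COc1cc(CO)ccc1OCc1ccccc1 | starting material
15 | 1-(benzyloxy)-4-(bromomethyl)-2-methoxybenzene | COc1cc(CBr)ccc1OCc1ccccc1 | intermediate
16 | lithium enolate of 13 | [Li]OC1=C(O[Si](CC)(CC)CC)[C@@H](C2(SCCCS2)c2cc(OC)c(OCc3ccccc3)c(c2)-c2cc(CO[Si](C)(C)C(C)(C)C)cc(OC)c2OCc2ccccc2)[C@H](O[C@@H]2C[C@H](C)CC[C@H]2C(C)C)O1 | intermediate (not isolated)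
17 | (3S,4R,5R)-3-benzylated silyloxy lactone of the biaryl half | O=C1O[C@@H](O[C@@H]2C[C@H](C)CC[C@H]2C(C)C)[C@H](C2(SCCCS2)c2cc(OC)c(OCc3ccccc3)c(c2)-c2cc(CO[Si](C)(C)C(C)(C)C)cc(OC)c2OCc2ccccc2)[C@@]1(O[Si](CC)(CC)CC)Cc1ccc(OCc2ccccc2)c(OC)c1 | intermediate
18 | ring B benzylic bromide from 17 | O=C1O[C@@H](O[C@@H]2C[C@H](C)CC[C@H]2C(C)C)[C@H](C2(SCCCS2)c2cc(OC)c(OCc3ccccc3)c(c2)-c2cc(CBr)cc(OC)c2OCc2ccccc2)[C@@]1(O[Si](CC)(CC)CC)Cc1ccc(OCc2ccccc2)c(OC)c1 | intermediate
19 | 4-(benzyloxy)-3-methoxybenzaldehyde | COc1cc(C=O)ccc1OCc1ccccc1 | starting material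
20 | 2-[4-(benzyloxy)-3-methoxyphenyl]-1,3-dithiane | COc1cc(ccc1OCc1ccccc1)C1SCCCS1 | intermediate
21 | 2-lithio derivative of 20 | [Li]C1(SCCCS1)c1ccc(OCc2ccccc2)c(OC)c1 | intermediate (not isolated)
22 | lithium enolate of the 1,4-adduct of 21 and 9 | [Li]OC1=C[C@@H](C2(SCCCS2)c2ccc(OCc3ccccc3)c(OC)c2)[C@H](O[C@@H]2C[C@H](C)CC[C@H]2C(C)C)O1 | intermediate (not isolated)
23 | (4R,5R)-3-hydroxy lactone of the guaiacyl half, C3 epimers | O=C1O[C@@H](O[C@@H]2C[C@H](C)CC[C@H]2C(C)C)[C@H](C2(SCCCS2)c2ccc(OCc3ccccc3)c(OC)c2)C1O | intermediate
24 | 3-O-triethylsilyl ether of 23 | O=C1O[C@@H](O[C@@H]2C[C@H](C)CC[C@H]2C(C)C)[C@H](C2(SCCCS2)c2ccc(OCc3ccccc3)c(OC)c2)C1O[Si](CC)(CC)CC | intermediate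
25 | lithium enolate of 24 | [Li]OC1=C(O[Si](CC)(CC)CC)[C@@H](C2(SCCCS2)c2ccc(OCc3ccccc3)c(OC)c2)[C@H](O[C@@H]2C[C@H](C)CC[C@H]2C(C)C)O1 | intermediate (not isolated)
26 | bis-lactone (both lactones 3S,4R,5R; two dithianes; two triethylsilyl ethers) | O=C1O[C@@H](O[C@@H]2C[C@H](C)CC[C@H]2C(C)C)[C@H](C2(SCCCS2)c2ccc(OCc3ccccc3)c(OC)c2)[C@@]1(O[Si](CC)(CC)CC)Cc1cc(OC)c(OCc2ccccc2)c(c1)-c1cc(cc(OC)c1OCc1ccccc1)C1(SCCCS1)[C@H]1[C@H](O[C@@H]2C[C@H](C)CC[C@H]2C(C)C)OC(=O)[C@]1(O[Si](CC)(CC)CC)Cc1ccc(OCc2ccccc2)c(OC)c1 | intermediate
27 | bis(keto lactone) | O=C1O[C@@H](O[C@@H]2C[C@H](C)CC[C@H]2C(C)C)[C@H](C(=O)c2ccc(OCc3ccccc3)c(OC)c2)[C@@]1(O[Si](CC)(CC)CC)Cc1cc(OC)c(OCc2ccccc2)c(c1)-c1cc(cc(OC)c1OCc1ccccc1)C(=O)[C@H]1[C@H](O[C@@H]2C[C@H](C)CC[C@H]2C(C)C)OC(=O)[C@]1(O[Si](CC)(CC)CC)Cc1ccc(OCc2ccccc2)c(OC)c1 | intermediate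
28 | bis(triethylsilyl ether) of the bis-tetraol, carbinol epimers | COc1cc(ccc1OCc1ccccc1)C(O)[C@@H](CO)[C@@](CO)(O[Si](CC)(CC)CC)Cc1cc(OC)c(OCc2ccccc2)c(c1)-c1cc(cc(OC)c1OCc1ccccc1)C(O)[C@@H](CO)[C@@](CO)(O[Si](CC)(CC)CC)Cc1ccc(OCc2ccccc2)c(OC)c1 | intermediate
29 | bis-tetraol, carbinol epimers (precursor of the key step) | COc1cc(ccc1OCc1ccccc1)C(O)[C@@H](CO)[C@@](CO)(O)Cc1cc(OC)c(OCc2ccccc2)c(c1)-c1cc(cc(OC)c1OCc1ccccc1)C(O)[C@@H](CO)[C@@](CO)(O)Cc1ccc(OCc2ccccc2)c(OC)c1 | intermediate
30 | tetra-O-benzyl ether of the target (product of the key step) | COc1cc(ccc1OCc1ccccc1)C[C@@]1(O)CO[C@H](c2cc(OC)c(OCc3ccccc3)c(c2)-c2cc(cc(OC)c2OCc2ccccc2)C[C@@]2(O)CO[C@H](c3ccc(OCc4ccccc4)c(OC)c3)[C@H]2CO)[C@H]1CO | intermediate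
31 | CNP0269573.1, bis-oxolane tetraphenol | COc1cc(C[C@@]2(O)CO[C@H](c3cc(OC)c(O)c(-c4cc(C[C@@]5(O)CO[C@H](c6ccc(O)c(OC)c6)[C@H]5CO)cc(OC)c4O)c3)[C@H]2CO)ccc1O | target

## Step count and least certain steps

Total: 19 steps. Longest linear sequence: 14 steps (steps 1, 3, 4, 5, 6, 7, 9, 10, 14, 15, 16, 17, 18, 19). Where 2 and 15 can be bought, the total falls to 17.

**Step 18 (key step).** The most likely failure is carbon instead of oxygen capture: attack of the C7' ring on the benzylic cation would close an aryltetralin irreversibly, most readily in the half whose C7' ring is the unhindered guaiacyl ring, and prolonged acid contact of the product would feed the same leak. Incomplete funnelling to the 2,3-trans isomer, or intermolecular etherification at higher concentration, are lesser risks. Fallback: the route sets out from 29, whose four benzyl ethers are removed first by hydrogenolysis (H2, Pd/C, EtOAc) to give the free-phenol bis-tetraol F1. Warming F1 in a weakly acidic buffer (acetate, aqueous dioxane, 50 °C) should generate para-quinone methides instead of O-benzylated cations. These neutral electrophiles add the C5 hydroxyls reversibly (oxa-Michael addition) and are much less prone to arylation. The detour returns to the route at 31, bypasses 30, and would also serve if the hydrogenolysis of step 19 were to over-reduce the benzylic ring oxygens.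

**Step 6 (and its twin, step 12).** The enolate or the product alkoxide may be intercepted by the sulfonylimine released from the oxaziridine, the thioacetal sulfur may be oxidised, or proton transfer may compete with conjugate addition on the hindered biaryl anion. Fallback: setting out from 8 and 9, the enolate is protonated and the simple adduct, the lactone F2, is isolated. F2 is then converted to its potassium enolate with KN(SiMe3)2 and oxygenated with dioxygen in the presence of P(OEt)3, a hydroperoxide pathway that releases no imine. The sequence returns at 12.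

**Step 9 (and step 14).** Enolisation of the α-silyloxy lactone may be slow because the remaining hydrogen is flanked by the dithianyl group, and the bulky silyloxy group may erode the facial preference or favour O-alkylation. Fallback: setting out from 12, the unprotected hydroxy lactone is converted with two equivalents of LiN(iPr)2 into its dianion and C-benzylated with 15 to give the tertiary hydroxy lactone F3. Silylation of F3 with Et3SiOTf returns to the route at 17.

**Step 10.** The bromophosphonium reagent or adventitious HBr may attack the tertiary silyl ether, the menthyl acetal or thioacetal sulfur, and the electron-rich benzylic bromide may decompose on handling. Fallback: setting out from 17, buffered HF·pyridine removes only the primary silyl ether to give the benzylic alcohol F4. MsCl, Et3N and LiCl convert F4 into the benzylic chloride F5. F5 is used in place of 18 in the alkylation of step 14 with Bu4NI as an in situ iodide source, and the route is rejoined at 26.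

**Step 15.** The trivalent iodine reagent may oxidise the electron-rich arenes, the very hindered thioacetals may stall at sulfoxides, or the new ketone may trigger elimination of the acetal oxygen on the neighbouring carbon. Fallback: setting out from 26, the order is inverted. LiAlH4 first reduces both lactones with the dithianes in place, giving the dithiane bis-diol F6. Alkylative unmasking with MeI and CaCO3 in aqueous MeCN then gives the bis-ketone F7 (expected as its hemiketal). Immediate NaBH4 reduction returns to the route at 28.

## Further compounds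

F1 | step 18 | free-phenol bis-tetraol (29 without its four benzyl groups) | COc1cc(ccc1O)C(O)[C@@H](CO)[C@@](CO)(O)Cc1cc(OC)c(O)c(c1)-c1cc(cc(OC)c1O)C(O)[C@@H](CO)[C@@](CO)(O)Cc1ccc(O)c(OC)c1
F2 | step 6 | (4R,5R)-4-[2-(biaryl)-1,3-dithian-2-yl]-5-(menthyloxy)oxolan-2-one (12 without its hydroxyl) | O=C1O[C@@H](O[C@@H]2C[C@H](C)CC[C@H]2C(C)C)[C@H](C2(SCCCS2)c2cc(OC)c(OCc3ccccc3)c(c2)-c2cc(CO[Si](C)(C)C(C)(C)C)cc(OC)c2OCc2ccccc2)C1
F3 | step 9 | (3S,4R,5R)-3-benzylated 3-hydroxy lactone (17 without its triethylsilyl group) | O=C1O[C@@H](O[C@@H]2C[C@H](C)CC[C@H]2C(C)C)[C@H](C2(SCCCS2)c2cc(OC)c(OCc3ccccc3)c(c2)-c2cc(CO[Si](C)(C)C(C)(C)C)cc(OC)c2OCc2ccccc2)[C@@]1(O)Cc1ccc(OCc2ccccc2)c(OC)c1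
F4 | step 10 | ring B benzylic alcohol from 17 | O=C1O[C@@H](O[C@@H]2C[C@H](C)CC[C@H]2C(C)C)[C@H](C2(SCCCS2)c2cc(OC)c(OCc3ccccc3)c(c2)-c2cc(CO)cc(OC)c2OCc2ccccc2)[C@@]1(O[Si](CC)(CC)CC)Cc1ccc(OCc2ccccc2)c(OC)c1
F5 | step 10 | ring B benzylic chloride | O=C1O[C@@H](O[C@@H]2C[C@H](C)CC[C@H]2C(C)C)[C@H](C2(SCCCS2)c2cc(OC)c(OCc3ccccc3)c(c2)-c2cc(CCl)cc(OC)c2OCc2ccccc2)[C@@]1(O[Si](CC)(CC)CC)Cc1ccc(OCc2ccccc2)c(OC)c1
F6 | step 15 | dithiane bis-diol (both lactones of 26 reduced, dithianes and silyl ethers kept) | COc1cc(ccc1OCc1ccccc1)C1(SCCCS1)[C@@H](CO)[C@@](CO)(O[Si](CC)(CC)CC)Cc1cc(OC)c(OCc2ccccc2)c(c1)-c1cc(cc(OC)c1OCc1ccccc1)C1(SCCCS1)[C@@H](CO)[C@@](CO)(O[Si](CC)(CC)CC)Cc1ccc(OCc2ccccc2)c(OC)c1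
F7 | step 15 | bis-ketone (open keto form) | COc1cc(ccc1OCc1ccccc1)C(=O)[C@@H](CO)[C@@](CO)(O[Si](CC)(CC)CC)Cc1cc(OC)c(OCc2ccccc2)c(c1)-c1cc(cc(OC)c1OCc1ccccc1)C(=O)[C@@H](CO)[C@@](CO)(O[Si](CC)(CC)CC)Cc1ccc(OCc2ccccc2)c(OC)c1
A1 | alternative 1 | 4-(dimethylphenylsilyl) oxolane 1 joined to protected oxolane 2 | COc1cc(ccc1OCc7ccccc7)C[C@@]2([Si](C)(C)c8ccccc8)CO[C@H](c3cc(OC)c(OCc7ccccc7)c(c3)-c4cc(cc(OC)c4OCc7ccccc7)C[C@@]5(O[Si](CC)(CC)CC)CO[C@H](c6ccc(OCc7ccccc7)c(OC)c6)[C@H]5COCc7ccccc7)[C@H]2COCc7ccccc7
A2 | alternative 1 | (E)-allylsilane: [2-(4-benzyloxy-3-methoxybenzyl)-4-(benzyloxy)but-2-enyl]dimethylphenylsilane | C[Si](C)(c1ccccc1)C/C(Cc1ccc(OCc2ccccc2)c(OC)c1)=C/COCc1ccccc1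
A3 | alternative 1 | ring A aldehyde carrying protected oxolane 2 | O=Cc1cc(OC)c(OCc2ccccc2)c(c1)-c1cc(cc(OC)c1OCc1ccccc1)C[C@@]1(O[Si](CC)(CC)CC)CO[C@H](c2ccc(OCc3ccccc3)c(OC)c2)[C@H]1COCc1ccccc1
A4 | alternative 2 | bis(4-acetyl-2-aryl-4-benzyl-3-(benzyloxymethyl)oxolane) | COc1cc(ccc1OCc7ccccc7)C[C@@]2(C(C)=O)CO[C@H](c3cc(OC)c(OCc7ccccc7)c(c3)-c4cc(cc(OC)c4OCc7ccccc7)C[C@@]5(C(C)=O)CO[C@H](c6ccc(OCc7ccccc7)c(OC)c6)[C@H]5COCc7ccccc7)[C@H]2COCc7ccccc7
A5 | alternative 2 | bis(2-aryl-4-methyl-4-[(E)-alkenyl]-1,3-dioxolane), acetal carbons as epimer mixtures | COc1cc(ccc1OCc1ccccc1)C/C(=C\COCc1ccccc1)[C@]1(C)COC(O1)c1cc(OC)c(OCc2ccccc2)c(c1)-c1cc(cc(OC)c1OCc1ccccc1)C/C(=C\COCc1ccccc1)[C@]1(C)COC(O1)c1ccc(OCc2ccccc2)c(OC)c1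
A6 | alternative 3 | bis(bridgehead-hydroxy furofuran), C7' aryl groups drawn exo | O[C@]12CO[C@H](c3cc(OC)c(OC(=O)C(C)(C)C)c(c3)-c4cc(cc(OC)c4OCc7ccccc7)[C@H]5OC[C@@H]6[C@@H](c8ccc(OC(=O)C(C)(C)C)c(OC)c8)OC[C@]56O)[C@H]1CO[C@@H]2c9ccc(OCc7ccccc7)c(OC)c9
A7 | alternative 3 | bis(2-aryl-3-[(arylmethoxy)methyl]oxolan-4-one), 2,3-trans | COc1cc(ccc1OCc1ccccc1)COC[C@H]1C(=O)CO[C@@H]1c1cc(OC)c(OC(=O)C(C)(C)C)c(c1)-c1cc(cc(OC)c1OCc1ccccc1)COC[C@H]1C(=O)CO[C@@H]1c1ccc(OC(=O)C(C)(C)C)c(OC)c1
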